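The plan leaves the cyclopropane to the end. Removing C6' from C1' and C5' turns the thujane unit into a spiro cyclopentenol (ring E: C4', C3', C2', C1', C5') on a finished ring A–D core. The feature exploited is that the cyclopropane sits on the ring E face turned toward arene carbon C14 and the C13 isopropyl group. A C2' hydroxyl on that same face carries the zinc carbenoid there. One operation forms C1'–C6' and C5'–C6', closes the three-membered ring and sets C1' and C5'. The precursor is a hexacycle with a C1'=C5' alkene, an allylic C2'–OH, a C10' silyl ether, a C6 dioxolane and a MOM-protected catechol.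

Key step: step 18

Assumption: abietane numbering C1–C20 for rings A–C, primes for the ten added carbons, ring D = C7, C8, C14, C4', C10'; the SMILES places H-5 cis to the C10 methyl (5β-H) and has C20 as CH3, so carnosic acid must be corrected at both sites (steps 2–4 and 8), and the transient C7 centre is drawn with H-7 α, which is expected in the 5β series and puts C6 and O-10' trans on ring D.

Step 1
Reactants: 1 carnosic acid
Product: 2 methoxymethyl 11,12-bis(methoxymethoxy)abieta-8,11,13-trien-20-oate
Conditions: NaH, MOMCl, DMF, 0 °C to rt, Ar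
Reagents that add atoms: chloromethyl methyl ether (MOMCl), COCCl
Why: Williamson-type O-alkylation of the carboxylate and both phenoxides by the very reactive chloromethyl ether masks the air-sensitive catechol as base-stable acetals and turns the acid into a reducible ester, with no stereocentre touched.

Step 2
Reactants: 2 methoxymethyl 11,12-bis(methoxymethoxy)abieta-8,11,13-trien-20-oate
Product: 3 11,12-bis(methoxymethoxy)abieta-8,11,13-trien-20-ol
Conditions: LiAlH4, THF, reflux
Reagents that add atoms: none
Why: Ester reduction with LiAlH4 at reflux reaches even the neopentyl C20 carbonyl, while aryl MOM ethers are inert to hydride.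

Step 3
Reactants: 3 11,12-bis(methoxymethoxy)abieta-8,11,13-trien-20-ol
Product: 4 11,12-bis(methoxymethoxy)abieta-8,11,13-trien-20-al
Conditions: DMP, CH2Cl2, 0 °C to rt
Reagents that add atoms: none
Why: Dess–Martin oxidation stops at the non-enolisable C20 aldehyde under nearly neutral conditions that leave the acetals intact.

Step 4
Reactants: 4 11,12-bis(methoxymethoxy)abieta-8,11,13-trien-20-al
Product: 6 11,12-bis(methoxymethoxy)abieta-8,11,13-triene, via C20 hydrazone 5 (not isolated)
Conditions: N2H4·H2O, KOH, diethylene glycol, 130 then 200 °C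
Reagents that add atoms: none
Why: Wolff–Kishner reduction (Huang–Minlon procedure) converts the angular CHO into the C20 methyl group of the target through hydrazone, diazenyl anion and loss of N2, which avoids any C20 cation or radical that could trigger aryl migration and expansion of ring B.

Step 5
Reactants: 6 11,12-bis(methoxymethoxy)abieta-8,11,13-triene
Product: 7 14-bromo-11,12-bis(methoxymethoxy)abieta-8,11,13-triene
Conditions: NBS, MeCN, 0 °C to rt, dark
Reagents that add atoms: N-bromosuccinimide, O=C1CCC(=O)N1Br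
Why: In this electrophilic aromatic bromination C14 is the only free ring position and lies para to the C11 oxygen, and a polar solvent in the dark suppresses benzylic radical bromination.

Step 6
Reactants: 7 14-bromo-11,12-bis(methoxymethoxy)abieta-8,11,13-triene
Product: 8 14-bromo-11,12-bis(methoxymethoxy)abieta-6,8,11,13-tetraene
Conditions: DDQ, dioxane, 100 °C
Reagents that add atoms: none
Why: In this DDQ dehydrogenation, hydride loss from C7 gives a benzylic cation stabilised by the para C12 oxygen and loss of H-6 gives the styrene, while quaternary C10 blocks further aromatisation and the isopropyl C–H, held in the arene plane by its two ortho neighbours, is poorly aligned for hydride loss.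

Step 7
Reactants: 8 14-bromo-11,12-bis(methoxymethoxy)abieta-6,8,11,13-tetraene
Product: 10 14-bromo-11,12-bis(methoxymethoxy)-5α-abieta-8,11,13-trien-6-one, via alpha-epoxide 9 (not isolated)
Conditions: DMDO, acetone–CH2Cl2, −20 °C; evaporate; BF3·OEt2 (10 mol %), CH2Cl2, −78 °C
Reagents that add atoms: dimethyldioxirane, CC1(C)OO1
Why: Neutral epoxidation from the α face (away from the axial C10 methyl) is followed by a Meinwald rearrangement in which the Lewis acid opens the oxirane at benzylic C7 and a 1,2-hydride shift from C6 places the carbonyl at C6, with C5 untouched.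

Step 8
Reactants: 10 14-bromo-11,12-bis(methoxymethoxy)-5α-abieta-8,11,13-trien-6-one
Product: 11 14-bromo-11,12-bis(methoxymethoxy)-5β-abieta-8,11,13-trien-6-one
Conditions: NaOMe, MeOH–THF (degassed), 60 °C; separation, recovered 10 resubmitted
Reagents that add atoms: none
Why: Base-mediated epimerisation through the C5 enolate under thermodynamic control sets C5, and the A/B-cis (5β-H) ketone should be favoured because cis fusion suits the flattened ring B (three sp2 atoms) and moves the C4 methyl groups out of the plane of the C6 carbonyl, while enolisation toward C7 is harmless.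

Step 9
Reactants: 11 14-bromo-11,12-bis(methoxymethoxy)-5β-abieta-8,11,13-trien-6-one; 12 ethyl (E)-4-oxobut-2-enoate
Product: 14 anti aldol adduct with C7–C10' bond, via boron enolate 13 (not isolated)
Conditions: Cy2BCl, Et3N, Et2O, −78 to 0 °C; 12, −78 °C; pH 7 buffer, MeOH, H2O2, 0 °C
Reagents that add atoms: none
Why: In this boron aldol reaction through a closed Zimmerman–Traxler transition state, the ring-locked (E)-enolate gives the anti adduct and the aldehyde reaches C7 from the β face because C4 with its methyl groups hangs pseudoaxially under the α face of the cis-fused enolate, which together set C7 (H-7 α) and C10' (oxygen α once ring D is closed).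

Step 10
Reactants: 14 anti aldol adduct with C7–C10' bond
Product: 15 C10' tert-butyldimethylsilyl ether of 14
Conditions: TBSOTf, 2,6-lutidine, CH2Cl2, −78 to 0 °C
Reagents that add atoms: tert-butyldimethylsilyl triflate, CC(C)(C)[Si](C)(C)OS(=O)(=O)C(F)(F)F
Why: Silylation with the triflate and a hindered pyridine base is fast at low temperature, so the aldol is capped before retro-aldol cleavage or dehydration, and the bulky non-coordinating ether later steers the Claisen step and keeps O-10' from binding zinc.

Step 11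
Reactants: 15 C10' tert-butyldimethylsilyl ether of 14
Product: 16 C6 ethylene ketal of 15
Conditions: (TMSOCH2)2, TMSOTf (10 mol %), CH2Cl2, −78 to −20 °C
Reagents that add atoms: 1,2-bis(trimethylsilyloxy)ethane, C[Si](C)(C)OCCO[Si](C)(C)C
Why: In this Noyori ketalisation the silyl-transfer acetalisation of the electrophilic 2-tetralone-type carbonyl is driven irreversibly by formation of the disiloxane and runs cold enough to spare MOM and TBS groups, and masking C6 removes the acidity of H-7 and with it β-elimination of the C10' silyloxy group in every later basic step.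

Step 12
Reactants: 16 C6 ethylene ketal of 15
Product: 17 ring D closed (Z)-exocyclic enoate
Conditions: Pd2(dba)3 (5 mol %), [HP(t-Bu)3]BF4 (12 mol %), Cy2NMe, dioxane, 90 °C
Reagents that add atoms: none
Why: In this intramolecular Heck reaction (5-exo-trig) the bulky electron-rich phosphine lets zerovalent palladium insert into the doubly ortho-substituted C14–Br bond, syn carbopalladation joins C14 to the enoate β-carbon C4', and syn β-hydride elimination of H-4' gives the exocyclic enoate with the ester cis to C10' and away from the isopropyl group.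

Step 13
Reactants: 17 ring D closed (Z)-exocyclic enoate
Product: 18 (Z)-allylic alcohol C4'=C5'H–CH2OH
Conditions: i-Bu2AlH, CH2Cl2, −78 °C
Reagents that add atoms: none
Why: 1,2-Reduction of the conjugated ester by i-Bu2AlH gives the primary allylic alcohol, and the ketal, acetals and silyl ether are inert.

Step 14
Reactants: 18 (Z)-allylic alcohol C4'=C5'H–CH2OH
Product: 19 C4' quaternary dimethylamide with vinyl group
Conditions: MeC(OMe)2NMe2, toluene, 110 °C
Reagents that add atoms: N,N-dimethylacetamide dimethyl acetal, COC(C)(OC)N(C)C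
Why: In this Eschenmoser–Claisen rearrangement under neutral conditions, the ketene N,O-acetal formed on the allylic oxygen delivers its CH2 terminus (C3') suprafacially to C4' over the β face, anti to the neighbouring α-oriented C10' silyloxy group, which sets the future spiro carbon with C3' β and vinyl C5' α whatever the alkene geometry.

Step 15
Reactants: 19 C4' quaternary dimethylamide with vinyl group; 20 2-bromo-3-methylbut-1-ene
Product: 22 cross-conjugated dienone, via alkenyllithium 21 (not isolated)
Conditions: 20, t-BuLi (2 equiv), Et2O, −78 °C; 19 in THF, −78 to 0 °C; H2O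
Reagents that add atoms: none
Why: Bromine–lithium exchange is followed by acylation of the alkenyllithium by the tertiary amide, whose tetrahedral lithium adduct survives until the quench, so that addition stops at the ketone (C2') carrying C1' and its isopropyl group.

Step 16
Reactants: 22 cross-conjugated dienone
Product: 23 spiro cyclopentenone
Conditions: second-generation Grubbs catalyst RuCl2(=CHPh)(PCy3)(SIMes) (10 mol %), toluene, 80 °C, Ar sparge
Reagents that add atoms: none
Why: In this ring-closing metathesis the full substitution at C4' favours closure to the five-membered ring E and loss of ethene drives formation of the trisubstituted C1'=C5' enone.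

Step 17
Reactants: 23 spiro cyclopentenone
Product: 24 spiro cyclopentenol with C2'–OH on the C14 face
Conditions: NaBH4, CeCl3·7H2O, MeOH–THF, −78 to −20 °C
Reagents that add atoms: none
Why: In this Luche 1,2-reduction hydride reaches C2' from the ring E face on the C10' side, which near C2' shows only H-10', whereas the other face is capped by C14 and the isopropyl methine, so the new hydroxyl ends up on the C14 face.

Step 18
Reactants: 24 spiro cyclopentenol with C2'–OH on the C14 face
Product: 26 C2'-hydroxy thujane adduct, via iodomethylzinc alkoxide 25 (not isolated)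
Conditions: Et2Zn, CH2I2, CH2Cl2, −20 °C to rt
Reagents that add atoms: diiodomethane, ICI
Why: Et2Zn deprotonates the C2' alcohol and exchange with CH2I2 gives alkoxide-bound carbenoid 25, which hands its methylene carbon (C6') to C1'=C5' in a single three-centre event of the butterfly type, so that both new bonds arise on one alkene face. The closest known reaction type is the hydroxyl-directed Simmons–Smith (Furukawa) cyclopropanation of cyclopent-2-enols and related cyclic allylic alcohols, which gives the syn cyclopropyl carbinol. The three-membered ring (C1', C5', C6') closes by [2+1] addition of the tethered carbenoid to the ring E alkene, and a cis-fused bicyclo[3.1.0]hexane is the only possible fusion. C1' and C5' are both controlled by the C2' stereocentre, because the zinc-bound oxygen holds the carbenoid on its own face of ring E. The step needs facial selectivity against the steric bias (C6' syn to C14), secured by the covalent O–Zn tether and its rate acceleration and supported by the C10' oxygen being locked in a bulky silyl ether that cannot bind zinc and partly screens the opposite face near C5'; chemoselectivity is no issue, since no other alkene or free hydroxyl is present.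

Step 19
Reactants: 26 C2'-hydroxy thujane adduct
Product: 27 C2' cyclopropyl ketone
Conditions: DMP, CH2Cl2, 0 °C to rt
Reagents that add atoms: none
Why: Dess–Martin oxidation of the only free alcohol gives the cyclopropyl ketone without the strong acid or radical conditions that could open the three-membered ring.

Step 20
Reactants: 27 C2' cyclopropyl ketone
Product: 29 C2'-deoxy thujane adduct, via C2' hydrazone 28 (not isolated)
Conditions: N2H4·H2O, EtOH, 80 °C; evaporate; KOt-Bu, DMSO, rt to 70 °C
Reagents that add atoms: none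
Why: In this Wolff–Kishner reduction of the preformed hydrazone, the anionic diazenide path protonates C2' without a cyclopropylcarbinyl radical or cation, so the ring should survive as in the classical reduction of bicyclo[3.1.0]hexan-2-ones, and the ketal, MOM and silyl groups tolerate base (loss of the silyl group here would be harmless).

Step 21
Reactants: 29 C2'-deoxy thujane adduct
Product: 30 11,12-catechol with free C6 ketone and C10' alcohol
Conditions: 2 M aq HCl, THF–MeOH, 40 °C, Ar
Reagents that add atoms: water, O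
Why: Acid hydrolysis removes the strained dioxolane, both aryl MOM acetals and the silyl ether in one operation, with C5 next to the freed ketone already in the configuration preferred at equilibrium and C7 about to become sp2.

Step 22
Reactants: 30 11,12-catechol with free C6 ketone and C10' alcohol
Product: 32 target quinone methide CNP0178265.2, via ortho-quinone 31 (not isolated)
Conditions: Ag2O, Et2O, rt
Reagents that add atoms: none
Why: Ag2O oxidises the catechol to the ortho-quinone, whose H-7 (α to C6=O and vinylogously acidified by the quinone) moves to O-11 in the tautomerisation known for 6-oxo-11,12-catechols of the abietane series, giving the 11-hydroxy-12-oxo quinone methide with C7=C8, erasing the C7 centre and leaving the secondary C10' alcohol untouched.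

Compound list
1 | carnosic acid (11,12-dihydroxyabieta-8,11,13-trien-20-oic acid, 5α-H) | CC(C)C1=C(O)C(O)=C2C(=C1)CC[C@@H]3[C@@]2(CCCC3(C)C)C(=O)O | starting material
2 | methoxymethyl 11,12-bis(methoxymethoxy)abieta-8,11,13-trien-20-oate (5α-H) | CC(C)c1cc2CC[C@H]3C(C)(C)CCC[C@]3(C(=O)OCOC)c2c(OCOC)c1OCOC | intermediate
3 | 11,12-bis(methoxymethoxy)abieta-8,11,13-trien-20-ol | CC(C)c1cc2CC[C@H]3C(C)(C)CCC[C@]3(CO)c2c(OCOC)c1OCOC | intermediate
4 | 11,12-bis(methoxymethoxy)abieta-8,11,13-trien-20-al | CC(C)c1cc2CC[C@H]3C(C)(C)CCC[C@]3(C=O)c2c(OCOC)c1OCOC | intermediate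
5 | hydrazone of aldehyde 4 | CC(C)c1cc2CC[C@H]3C(C)(C)CCC[C@]3(C=NN)c2c(OCOC)c1OCOC | intermediate
6 | 11,12-bis(methoxymethoxy)abieta-8,11,13-triene (5α-H, 10β-CH3) | CC(C)c1cc2CC[C@H]3C(C)(C)CCC[C@]3(C)c2c(OCOC)c1OCOC | intermediate
7 | 14-bromo-11,12-bis(methoxymethoxy)abieta-8,11,13-triene | CC(C)c1c(Br)c2CC[C@H]3C(C)(C)CCC[C@]3(C)c2c(OCOC)c1OCOC | intermediate
8 | 14-bromo-11,12-bis(methoxymethoxy)abieta-6,8,11,13-tetraene | CC(C)c1c(Br)c2C=C[C@H]3C(C)(C)CCC[C@]3(C)c2c(OCOC)c1OCOC | intermediate
9 | 6α,7α-epoxide of 8 | CC(C)c1c(Br)c2[C@@H]4O[C@@H]4[C@H]3C(C)(C)CCC[C@]3(C)c2c(OCOC)c1OCOC | intermediate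
10 | 14-bromo-11,12-bis(methoxymethoxy)-5α-abieta-8,11,13-trien-6-one (A/B trans) | CC(C)c1c(Br)c2CC(=O)[C@H]3C(C)(C)CCC[C@]3(C)c2c(OCOC)c1OCOC | intermediate
11 | 14-bromo-11,12-bis(methoxymethoxy)-5β-abieta-8,11,13-trien-6-one (A/B cis, H-5 syn to C20) | CC(C)c1c(Br)c2CC(=O)[C@@H]3C(C)(C)CCC[C@]3(C)c2c(OCOC)c1OCOC | intermediate
12 | ethyl (E)-4-oxobut-2-enoate | CCOC(=O)/C=C/C=O | starting material
13 | dicyclohexylboron C6=C7 enolate of 11 | CC(C)c1c(Br)c2C=C(OB(C4CCCCC4)C5CCCCC5)[C@@H]3C(C)(C)CCC[C@]3(C)c2c(OCOC)c1OCOC | intermediate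
14 | anti aldol: 11 carrying at C7 (β face, H-7 α) the chain C10'H(OH)–C4'H=C5'H–CO2Et (E) | CC(C)c1c(Br)c2[C@@H]([C@@H](O)/C=C/C(=O)OCC)C(=O)[C@@H]3C(C)(C)CCC[C@]3(C)c2c(OCOC)c1OCOC | intermediate
15 | C10' TBS ether of 14 | CC(C)c1c(Br)c2[C@@H]([C@@H](O[Si](C)(C)C(C)(C)C)/C=C/C(=O)OCC)C(=O)[C@@H]3C(C)(C)CCC[C@]3(C)c2c(OCOC)c1OCOC | intermediate
16 | C6 ethylene ketal of 15 | CC(C)c1c(Br)c2[C@@H]([C@@H](O[Si](C)(C)C(C)(C)C)/C=C/C(=O)OCC)C4(OCCO4)[C@@H]3C(C)(C)CCC[C@]3(C)c2c(OCOC)c1OCOC | intermediate
17 | ring D closed (C14–C4') exocyclic enoate, C4'=C5'H–CO2Et (Z, ester cis to C10'), 10'α-OTBS, H-7 α, 5β-H, C6 ketal | CC(C)c1c(OCOC)c(OCOC)c2c3c1/C(=C/C(=O)OCC)[C@H](O[Si](C)(C)C(C)(C)C)[C@H]3C7(OCCO7)[C@@H]4C(C)(C)CCC[C@]24C | intermediate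
18 | (Z)-allylic alcohol from 17 (C4'=C5'H–CH2OH) | CC(C)c1c(OCOC)c(OCOC)c2c3c1/C(=C/CO)[C@H](O[Si](C)(C)C(C)(C)C)[C@H]3C7(OCCO7)[C@@H]4C(C)(C)CCC[C@]24C | intermediate
19 | amide with quaternary C4': vinyl (C5') on the α face, CH2C(O)NMe2 (C3', C2') on the β face | CC(C)c1c(OCOC)c(OCOC)c2c3c1[C@@](C=C)(CC(=O)N(C)C)[C@H](O[Si](C)(C)C(C)(C)C)[C@H]3C7(OCCO7)[C@@H]4C(C)(C)CCC[C@]24C | intermediate
20 | 2-bromo-3-methylbut-1-ene | CC(C)C(Br)=C | starting material
21 | (3-methylbut-1-en-2-yl)lithium | [Li]C(=C)C(C)C | intermediate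
22 | dienone: C4'(CH=CH2)–CH2–C(=O)–C(=CH2)–CH(CH3)2 | CC(C)c1c(OCOC)c(OCOC)c2c3c1[C@@](C=C)(CC(=O)C(=C)C(C)C)[C@H](O[Si](C)(C)C(C)(C)C)[C@H]3C7(OCCO7)[C@@H]4C(C)(C)CCC[C@]24C | intermediate
23 | spiro cyclopentenone (C2'=O, C1'(iPr)=C5'H, spiro C4') | CC(C)c1c(OCOC)c(OCOC)c2c3c1[C@@]5(CC(=O)C(C(C)C)=C5)[C@H](O[Si](C)(C)C(C)(C)C)[C@H]3C7(OCCO7)[C@@H]4C(C)(C)CCC[C@]24C | intermediate
24 | hexacyclic spiro cyclopentenol, C2'–OH on the ring E face toward C14, C6 ketal, 10'α-OTBS, bis-MOM | CC(C)c1c(OCOC)c(OCOC)c2c3c1[C@@]5(C[C@H](O)C(C(C)C)=C5)[C@H](O[Si](C)(C)C(C)(C)C)[C@H]3C7(OCCO7)[C@@H]4C(C)(C)CCC[C@]24C | intermediate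
25 | iodomethylzinc alkoxide of 24 | CC(C)c1c(OCOC)c(OCOC)c2c3c1[C@@]5(C[C@H](O[Zn]CI)C(C(C)C)=C5)[C@H](O[Si](C)(C)C(C)(C)C)[C@H]3C7(OCCO7)[C@@H]4C(C)(C)CCC[C@]24C | intermediate
26 | C2'-hydroxy thujane adduct, cyclopropane (C1', C5', C6') and C2'–OH both on the C14 face | CC(C)c1c(OCOC)c(OCOC)c2c3c1[C@@]5(C[C@H](O)[C@]6(C(C)C)C[C@@H]65)[C@H](O[Si](C)(C)C(C)(C)C)[C@H]3C7(OCCO7)[C@@H]4C(C)(C)CCC[C@]24C | intermediate
27 | C2' cyclopropyl ketone | CC(C)c1c(OCOC)c(OCOC)c2c3c1[C@@]5(CC(=O)[C@]6(C(C)C)C[C@@H]65)[C@H](O[Si](C)(C)C(C)(C)C)[C@H]3C7(OCCO7)[C@@H]4C(C)(C)CCC[C@]24C | intermediate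
28 | C2' hydrazone of 27 | CC(C)c1c(OCOC)c(OCOC)c2c3c1[C@@]5(CC(=NN)[C@]6(C(C)C)C[C@@H]65)[C@H](O[Si](C)(C)C(C)(C)C)[C@H]3C7(OCCO7)[C@@H]4C(C)(C)CCC[C@]24C | intermediate
29 | C2'-deoxy thujane adduct (C2'H2), fully protected | CC(C)c1c(OCOC)c(OCOC)c2c3c1[C@@]5(CC[C@]6(C(C)C)C[C@@H]65)[C@H](O[Si](C)(C)C(C)(C)C)[C@H]3C7(OCCO7)[C@@H]4C(C)(C)CCC[C@]24C | intermediate
30 | 11,12-catechol, C6 ketone, 10'α-OH, H-7 α, 5β-H | CC(C)c1c(O)c(O)c2c3c1[C@@]5(CC[C@]6(C(C)C)C[C@@H]65)[C@H](O)[C@H]3C(=O)[C@@H]4C(C)(C)CCC[C@]24C | intermediate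
31 | 11,12-ortho-quinone of 30 | CC(C)C1=C2C3=C(C(=O)C1=O)[C@@]4(C)CCCC(C)(C)[C@H]4C(=O)[C@@H]3[C@@H](O)[C@]21CC[C@]2(C(C)C)C[C@@H]21 | intermediate
32 | CNP0178265.2 (11-hydroxy-6,12-dioxo quinone methide, C7=C8) | CC(C)C1=C2C3=C(C(=O)[C@@H]4C(C)(C)CCC[C@]4(C)C3=C(O)C1=O)[C@@H](O)[C@]21CC[C@]2(C(C)C)C[C@@H]21 | target

Total step count: 22. Longest linear sequence: 22 steps (1 to 32).

Steps most likely to fail

1) Step 18. The pocket between ring E and the C13 isopropyl methine is tight. Methylene transfer may therefore stall, or untethered carbenoid may attack the open face on the C10' side. The fallback sets out from 24 and comes back at 27. It uses the C2' oxygen as a covalent carrier for C6' instead of as a ligand for zinc.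
- KH and Bu3SnCH2I give the tributylstannylmethyl ether F1.
- n-BuLi starts a Still–Wittig [2,3] shift that moves the CH2O unit suprafacially from O-2' to C5'. This gives the C5'-hydroxymethyl cyclopentene F2, with C6' on the C14 face and the alkene at C1'=C2'.
- TsCl in pyridine gives the primary tosylate F3.
- BH3·THF followed by NaBO3 places oxygen at C2' and gives the hydroxy tosylate F4.
- DMP gives the keto tosylate F5.
- KOt-Bu forms the C1' enolate, which closes C1'–C6' by 3-exo-tet alkylation to 27.

2) Step 12. Oxidative addition at the doubly ortho-substituted, electron-rich bromide may be slow. Reduction of the C–Br bond, or drift of the new double bond into ring D, could then take over. The fallback sets out from 16 and comes back at 17.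
- t-BuLi at −100 °C exchanges the bromide.
- The aryllithium adds to the enoate in an intramolecular conjugate addition (5-exo-trig).
- The ester enolate is trapped with PhSeBr to give the α-phenylselanyl ester F6.
- H2O2 oxidation with syn elimination of the selenoxide toward H-4' restores the exocyclic enoate 17.

3) Step 16. The ruthenium carbene must load on a neopentyl vinyl group and then engage an electron-poor 1,1-disubstituted alkene that bears an isopropyl group. Stalling or intermolecular metathesis is therefore possible. The fallback sets out from 19 and comes back at 23, and it replaces metathesis by carbonyl condensation.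
- Isobutyllithium adds to the amide to give the isobutyl ketone F7.
- OsO4 (catalytic) with NaIO4 cleaves the vinyl group to the keto aldehyde F8.
- KOH in MeOH closes ring E by intramolecular aldol condensation of C1' onto the non-enolisable C5' aldehyde, giving 23.

Further compounds
F1 | step 18 | tributylstannylmethyl ether of 24 | CC(C)c1c(OCOC)c(OCOC)c2c3c1[C@@]5(C[C@H](OC[Sn](CCCC)(CCCC)CCCC)C(C(C)C)=C5)[C@H](O[Si](C)(C)C(C)(C)C)[C@H]3C7(OCCO7)[C@@H]4C(C)(C)CCC[C@]24C
F2 | step 18 | C5'-hydroxymethyl cyclopentene (C6' on the C14 face, C1'=C2') | CC(C)c1c(OCOC)c(OCOC)c2c3c1[C@@]5(CC=C(C(C)C)[C@@H]5CO)[C@H](O[Si](C)(C)C(C)(C)C)[C@H]3C7(OCCO7)[C@@H]4C(C)(C)CCC[C@]24C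
F3 | step 18 | primary tosylate of F2 | CC(C)c1c(OCOC)c(OCOC)c2c3c1[C@@]5(CC=C(C(C)C)[C@@H]5COS(=O)(=O)c6ccc(C)cc6)[C@H](O[Si](C)(C)C(C)(C)C)[C@H]3C7(OCCO7)[C@@H]4C(C)(C)CCC[C@]24C
F4 | step 18 | hydroxy tosylate (C2'–OH on the C10' face, H-1' on the same face) | CC(C)c1c(OCOC)c(OCOC)c2c3c1[C@@]5(C[C@@H](O)[C@H](C(C)C)[C@@H]5COS(=O)(=O)c6ccc(C)cc6)[C@H](O[Si](C)(C)C(C)(C)C)[C@H]3C7(OCCO7)[C@@H]4C(C)(C)CCC[C@]24C
F5 | step 18 | keto tosylate (C2'=O) | CC(C)c1c(OCOC)c(OCOC)c2c3c1[C@@]5(CC(=O)[C@H](C(C)C)[C@@H]5COS(=O)(=O)c6ccc(C)cc6)[C@H](O[Si](C)(C)C(C)(C)C)[C@H]3C7(OCCO7)[C@@H]4C(C)(C)CCC[C@]24C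
F6 | step 12 | α-phenylselanyl ester (ring D closed, H-4' α, C5' unassigned) | CC(C)c1c(OCOC)c(OCOC)c2c3c1[C@@H](C([Se]c5ccccc5)C(=O)OCC)[C@H](O[Si](C)(C)C(C)(C)C)[C@H]3C7(OCCO7)[C@@H]4C(C)(C)CCC[C@]24C
F7 | step 16 | isobutyl ketone | CC(C)c1c(OCOC)c(OCOC)c2c3c1[C@@](C=C)(CC(=O)CC(C)C)[C@H](O[Si](C)(C)C(C)(C)C)[C@H]3C7(OCCO7)[C@@H]4C(C)(C)CCC[C@]24C
F8 | step 16 | keto aldehyde | CC(C)c1c(OCOC)c(OCOC)c2c3c1[C@@](C=O)(CC(=O)CC(C)C)[C@H](O[Si](C)(C)C(C)(C)C)[C@H]3C7(OCCO7)[C@@H]4C(C)(C)CCC[C@]24C
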